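Everything rests on the C7–O bond of the 1,4-dioxane ring, between the benzylic carbon bearing the 3,4,5-trimethoxyphenyl ring (ring A) and the ring-B oxygen meta to the side chain. Because C7 is benzylic to an electron-rich arene and that phenol oxygen can reach it through a six-membered ring, DDQ can remove hydride from a plain C7 methylene and the phenol can capture the cation. One operation closes the dioxane ring and sets C7 trans to the C8 methyl. The precursor is the open (R)-1-arylpropan-2-yl ether of 5-hydroxyvanillin, with a free ortho phenol and a formyl group.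

Key step: step 3

Remark: C7 is the aryl-bearing and C8 the methyl-bearing dioxane carbon (neolignan labels); in benzodioxine numbering C8 is C2 (on O1, the oxygen next to the methoxy-bearing ring carbon) and C7 is C3, and the target is the trans (2R,3R) enantiomer.

Step 1
Reactants: 1 5-bromo-1,2,3-trimethoxybenzene; 2 (S)-propylene oxide
Product: 4 (2S)-1-(3,4,5-trimethoxyphenyl)propan-2-ol, via arylmagnesium bromide 3 (not isolated)
Conditions: Mg, I2 (cat.), THF, reflux; then CuI (10 mol %), 2, THF, −30 to 0 °C; 1 M HCl work-up
Reagents that add atoms: none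
Why: Copper-catalysed opening of an epoxide by an aryl Grignard reagent should occur by SN2 attack at the unsubstituted CH2 terminus, which leaves the stereocentre of 2 untouched and gives the S alcohol.

Step 2
Reactants: 4 (2S)-1-(3,4,5-trimethoxyphenyl)propan-2-ol; 5 3,4-dihydroxy-5-methoxybenzaldehyde (5-hydroxyvanillin)
Product: 6 3-hydroxy-5-methoxy-4-{[(2R)-1-(3,4,5-trimethoxyphenyl)propan-2-yl]oxy}benzaldehyde
Conditions: PPh3, DIAD, THF, 0 °C to rt (5 in slight excess, DIAD added last)
Reagents that add atoms: none
Why: Mitsunobu etherification displaces the activated secondary alcohol by SN2 with inversion to the R ether, and the betaine should deprotonate the more acidic 4-OH para to the formyl group, so that this oxygen is alkylated rather than the 3-OH.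

Step 3
Reactants: 6 3-hydroxy-5-methoxy-4-{[(2R)-1-(3,4,5-trimethoxyphenyl)propan-2-yl]oxy}benzaldehyde
Product: 7 (2R,3R)-8-methoxy-2-methyl-3-(3,4,5-trimethoxyphenyl)-2,3-dihydro-1,4-benzodioxine-6-carbaldehyde
Conditions: DDQ (1.2 equiv), 2,6-dichloropyridine, 4 Å MS, ClCH2CH2Cl, 0 °C to rt
Reagents that add atoms: none
Why: Proposed new method: DDQ should form a charge-transfer complex with electron-rich ring A of 6 and abstract hydride from the C7 methylene, giving a benzylic cation stabilised through the 4-methoxy group as a quinoid oxocarbenium ion, which the free ring-B phenol oxygen captures while the DDQ hydroquinone anion takes up the phenolic proton. The closest known reaction types are the DDQ-mediated oxidative cyclisation of electron-rich arylalkanes onto a tethered phenol or alcohol (flavan-type benzylic C–H etherification) and the acid-induced quinone-methide closure of C7-oxygenated aryl ethers to benzodioxane neolignans; closure of a 1,4-dioxane ring at an unoxygenated 3,4,5-trimethoxybenzylic CH2 has not been shown. The dioxane ring closes in 6-exo-trig fashion, the oxygen adding to C7 whose quinoid C7=C1′ bond stays outside the new ring. The new C7 stereocentre is controlled by the existing C8 centre: in the chair-like transition state the aryl group and the C8 methyl are both pseudo-equatorial, which should give the trans (2R,3R) isomer, also the more stable one. The step needs oxidation at C7 only and capture of the cation before it loses the C8 proton to an enol ether, which would erode C8; the formyl group makes ring B and its phenol harder to oxidise than ring A, the tethered phenol makes capture intramolecular and fast, and the weak pyridine buffer with sieves keeps acid and water away. Over-oxidation should be slow because the new benzylic ether oxygen is an aryl oxygen conjugated to the formyl-bearing ring, so a slight excess of DDQ suffices.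

Step 4
Reactants: 7 (2R,3R)-8-methoxy-2-methyl-3-(3,4,5-trimethoxyphenyl)-2,3-dihydro-1,4-benzodioxine-6-carbaldehyde; 8 triethyl phosphonoacetate
Product: 10 ethyl (2E)-3-[(2R,3R)-8-methoxy-2-methyl-3-(3,4,5-trimethoxyphenyl)-2,3-dihydro-1,4-benzodioxin-6-yl]prop-2-enoate, via sodium (diethoxyphosphoryl)(ethoxycarbonyl)methanide 9 (not isolated)
Conditions: NaH, THF, 0 °C; then 7, 0 °C to rt
Reagents that add atoms: none
Why: Horner–Wadsworth–Emmons olefination of an aromatic aldehyde by a stabilised phosphonate anion should be E-selective through equilibration of the oxaphosphetane intermediates, and neither dioxane stereocentre carries a proton acidic enough to be touched.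

Step 5
Reactants: 10 ethyl (2E)-3-[(2R,3R)-8-methoxy-2-methyl-3-(3,4,5-trimethoxyphenyl)-2,3-dihydro-1,4-benzodioxin-6-yl]prop-2-enoate
Product: 11 (2E)-3-[(2R,3R)-8-methoxy-2-methyl-3-(3,4,5-trimethoxyphenyl)-2,3-dihydro-1,4-benzodioxin-6-yl]prop-2-en-1-ol (target)
Conditions: iBu2AlH (2.5 equiv), CH2Cl2, −78 °C; aq potassium sodium tartrate work-up
Reagents that add atoms: none
Why: Hydride reduction of an α,β-unsaturated ester by iBu2AlH at low temperature proceeds by 1,2-delivery to the allylic alcohol and should leave the alkene geometry, the aryl ethers and both stereocentres unchanged.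

Compound list
1 | 5-bromo-1,2,3-trimethoxybenzene | COc1cc(Br)cc(OC)c1OC | starting material
2 | (S)-propylene oxide, (2S)-2-methyloxirane | C[C@H]1CO1 | starting material
3 | (3,4,5-trimethoxyphenyl)magnesium bromide | COc1cc([Mg]Br)cc(OC)c1OC | intermediate
4 | (2S)-1-(3,4,5-trimethoxyphenyl)propan-2-ol | C[C@H](O)Cc1cc(OC)c(OC)c(OC)c1 | intermediate
5 | 3,4-dihydroxy-5-methoxybenzaldehyde (5-hydroxyvanillin) | COc1cc(C=O)cc(O)c1O | starting material
6 | 3-hydroxy-5-methoxy-4-{[(2R)-1-(3,4,5-trimethoxyphenyl)propan-2-yl]oxy}benzaldehyde | C[C@@H](Oc1c(O)cc(C=O)cc1OC)Cc1cc(OC)c(OC)c(OC)c1 | intermediate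
7 | (2R,3R)-8-methoxy-2-methyl-3-(3,4,5-trimethoxyphenyl)-2,3-dihydro-1,4-benzodioxine-6-carbaldehyde (trans) | COc1cc([C@H]2Oc3cc(C=O)cc(OC)c3O[C@@H]2C)cc(OC)c1OC | intermediate
8 | triethyl phosphonoacetate | CCOC(=O)CP(=O)(OCC)OCC | starting material
9 | sodium (diethoxyphosphoryl)(ethoxycarbonyl)methanide | [Na+].CCOC(=O)[CH-]P(=O)(OCC)OCC | intermediate
10 | ethyl (2E)-3-[(2R,3R)-8-methoxy-2-methyl-3-(3,4,5-trimethoxyphenyl)-2,3-dihydro-1,4-benzodioxin-6-yl]prop-2-enoate | COc1cc([C@H]2Oc3cc(/C=C/C(=O)OCC)cc(OC)c3O[C@@H]2C)cc(OC)c1OC | intermediate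
11 | (2E)-3-[(2R,3R)-8-methoxy-2-methyl-3-(3,4,5-trimethoxyphenyl)-2,3-dihydro-1,4-benzodioxin-6-yl]prop-2-en-1-ol | COc1cc([C@H]2Oc3cc(/C=C/CO)cc(OC)c3O[C@@H]2C)cc(OC)c1OC | target

Total step count: 5
Longest linear sequence: 5 steps (1 → 4 → 6 → 7 → 10 → 11)

Steps most likely to fail

Step 3 (key step). Hydride abstraction at C7 may be too slow on the trimethoxyphenyl ring. The cation may also lose the C8 proton to an enol ether, be trapped by adventitious water, or the closed product may be oxidised a second time. The fallback carries the C7 oxygen through and closes the ring by the established acid-induced benzylic-cation closure. It sets out from bromide 1, converted into arylmagnesium bromide 3 as in step 1, and comes back at 7. Addition of 3 to purchased (S)-2-[(tert-butyldimethylsilyl)oxy]propanal (C[C@H](O[Si](C)(C)C(C)(C)C)C=O) in THF at −78 °C should give (1RS,2S)-2-[(tert-butyldimethylsilyl)oxy]-1-(3,4,5-trimethoxyphenyl)propan-1-ol F1. The C7 epimer mixture does not matter because C7 is ionised later. MOMCl and iPr2NEt should cap the benzylic hydroxyl to give tert-butyl({(2S)-1-(methoxymethoxy)-1-(3,4,5-trimethoxyphenyl)propan-2-yl}oxy)dimethylsilane F2. TBAF in THF should then free the C8 hydroxyl to give (2S)-1-(methoxymethoxy)-1-(3,4,5-trimethoxyphenyl)propan-2-ol F3. Mitsunobu coupling of F3 with 5 (PPh3, DIAD), again at the 4-OH and with inversion at C8, should give 3-hydroxy-5-methoxy-4-{[(2R)-1-(methoxymethoxy)-1-(3,4,5-trimethoxyphenyl)propan-2-yl]oxy}benzaldehyde F4. BF3·OEt2 in CH2Cl2 at −20 to 0 °C should then ionise the benzylic C7–O bond, and the ortho phenol should close the ring to the trans aldehyde 7.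

Step 2. Alkylation may occur at the 3-OH or at both phenols, the catechol may be consumed by the phosphine/azo reagents, or the activated alcohol may eliminate to the propenylarene. The fallback removes the regiochemical question by using a ring-B partner with a single phenol and introducing the second oxygen afterwards. It sets out from 4 and comes back at 6. Mitsunobu coupling of 4 with purchased 5-bromovanillin (COc1cc(C=O)cc(Br)c1O) should give 3-bromo-5-methoxy-4-{[(2R)-1-(3,4,5-trimethoxyphenyl)propan-2-yl]oxy}benzaldehyde F5. Miyaura borylation (B2pin2, Pd(dppf)Cl2, KOAc, dioxane, 80 °C) should give 3-methoxy-5-(4,4,5,5-tetramethyl-1,3,2-dioxaborolan-2-yl)-4-{[(2R)-1-(3,4,5-trimethoxyphenyl)propan-2-yl]oxy}benzaldehyde F6. Mild oxidation of the C–B bond (NaBO3·4H2O, THF/H2O, rt) should then deliver phenol 6.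

Step 1. Bromide from the magnesium salts may open the epoxide to a bromohydrin, attack may partly occur at the internal carbon, or the Grignard reagent may homocouple. The fallback builds the carbon skeleton first and sets the stereocentre by reduction. It sets out from 1 and comes back at 4. Palladium-catalysed mono-α-arylation of acetone ([Pd(cinnamyl)Cl]2, Mor-DalPhos, Cs2CO3, acetone, 90 °C) should give 1-(3,4,5-trimethoxyphenyl)propan-2-one F7. Enantioselective reduction with an (S)-selective ketoreductase (NADPH recycled by iPrOH) or with baker's yeast should then give alcohol 4.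

Further compounds
F1 | step 3 | (1RS,2S)-2-[(tert-butyldimethylsilyl)oxy]-1-(3,4,5-trimethoxyphenyl)propan-1-ol | C[C@H](O[Si](C)(C)C(C)(C)C)C(O)c1cc(OC)c(OC)c(OC)c1
F2 | step 3 | tert-butyl({(2S)-1-(methoxymethoxy)-1-(3,4,5-trimethoxyphenyl)propan-2-yl}oxy)dimethylsilane | C[C@H](O[Si](C)(C)C(C)(C)C)C(OCOC)c1cc(OC)c(OC)c(OC)c1
F3 | step 3 | (2S)-1-(methoxymethoxy)-1-(3,4,5-trimethoxyphenyl)propan-2-ol | C[C@H](O)C(OCOC)c1cc(OC)c(OC)c(OC)c1
F4 | step 3 | 3-hydroxy-5-methoxy-4-{[(2R)-1-(methoxymethoxy)-1-(3,4,5-trimethoxyphenyl)propan-2-yl]oxy}benzaldehyde | C[C@@H](Oc1c(O)cc(C=O)cc1OC)C(OCOC)c1cc(OC)c(OC)c(OC)c1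
F5 | step 2 | 3-bromo-5-methoxy-4-{[(2R)-1-(3,4,5-trimethoxyphenyl)propan-2-yl]oxy}benzaldehyde | C[C@@H](Oc1c(Br)cc(C=O)cc1OC)Cc1cc(OC)c(OC)c(OC)c1
F6 | step 2 | 3-methoxy-5-(4,4,5,5-tetramethyl-1,3,2-dioxaborolan-2-yl)-4-{[(2R)-1-(3,4,5-trimethoxyphenyl)propan-2-yl]oxy}benzaldehyde | C[C@@H](Oc1c(B2OC(C)(C)C(C)(C)O2)cc(C=O)cc1OC)Cc1cc(OC)c(OC)c(OC)c1
F7 | step 1 | 1-(3,4,5-trimethoxyphenyl)propan-2-one | CC(=O)Cc1cc(OC)c(OC)c(OC)c1
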